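Assumption: the SMILES has no stereocentre and no stereogenic double bond. The target is achiral, so no enantiocontrol is needed.

## Retrosynthetic overview
1. Target benzil ⇒ 3,5-diprenyl-2,4-dihydroxy-6-methoxy deoxybenzoin. One oxidant makes both the pyran (o-prenylphenol → o-quinone methide → oxa-6π closure) and the 1,2-dione (from ArCH2–C=O).
2. Diprenyl deoxybenzoin ⇒ unprenylated deoxybenzoin + two prenyl bromide, by double nuclear C-prenylation ortho to the 4-phenolate.
3. Deoxybenzoin ⇒ 5-methoxyresorcinol + 4-hydroxyphenylacetic acid, by Friedel–Crafts acylation.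
4. Ring order: rings A and B are bought. The pyran is the only ring made and it is closed last. No protecting groups are used.

## Route

Step 1
Reactants: 1 5-methoxyresorcinol (3,5-dihydroxyanisole); 2 4-hydroxyphenylacetic acid
Product: 3 1-(2,4-dihydroxy-6-methoxyphenyl)-2-(4-hydroxyphenyl)ethanone
Conditions: BF3·OEt2 (neat, as solvent), 85 °C, 1.5 h; then aq. NaOAc, rt; chromatography
Reagents that add atoms: none
Why: BF3-mediated Friedel–Crafts acylation of a phloroglucinol-type arene, in which two equivalent carbons (para to one OH, ortho to the other OH and to OMe) lead to 3 against a single carbon between the two OH groups, and the chelated ketone stops a second acylation.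

Step 2
Reactants: 3 1-(2,4-dihydroxy-6-methoxyphenyl)-2-(4-hydroxyphenyl)ethanone; 4 prenyl bromide (1-bromo-3-methylbut-2-ene)
Product: 5 1-[2,4-dihydroxy-6-methoxy-3,5-bis(3-methylbut-2-enyl)phenyl]-2-(4-hydroxyphenyl)ethanone
Conditions: 4 (2.3 equiv), KOH (2.3 equiv, slow addition, pH ca. 9), H2O/MeOH 4:1, N2, 0 °C to rt
Reagents that add atoms: prenyl bromide 4, CC(C)=CCBr
Why: Nuclear C-prenylation of an ambident acylphloroglucinol phenolate in a protic medium, where the hydrogen-bonded 4-phenolate (pKa ca. 7.5) reacts through both ortho carbons C3 and C5, while the ring B phenol (pKa ca. 10) and the CH2 stay protonated at this pH.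

Step 3
Reactants: 5 1-[2,4-dihydroxy-6-methoxy-3,5-bis(3-methylbut-2-enyl)phenyl]-2-(4-hydroxyphenyl)ethanone
Product: 10 1-[5-hydroxy-7-methoxy-2,2-dimethyl-8-(3-methylbut-2-enyl)-2H-chromen-6-yl]-2-(4-hydroxyphenyl)ethane-1,2-dione (target CNP0184805.0), via o-quinone methide 6 (not isolated), via chromene deoxybenzoin 7 (not isolated), via acyl p-quinone methide 8 (not isolated), via benzoin 9 (not isolated)
Conditions: DDQ (1.1 equiv), 1,4-dioxane, rt, 1 h; then H2O (5 vol %), DDQ (2.2 equiv), 50 °C
Reagents that add atoms: water, O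
Why: Proposed new method: DDQ removes hydride from the benzylic CH2 of the C3 prenyl group while the free 4-OH loses its proton, and the resulting (Z)-o-quinone methide 6 closes by oxa-6π electrocyclisation to 7 as prenylphenol oxidocyclases are thought to do (closest known type: DDQ cyclodehydrogenation of o-prenylphenols, where a carbonyl-chelated ortho OH stays out of the ring); more DDQ then oxidises the enol of 7, a vinylogous hydroquinone, to 8, which adds water to give 9 and is dehydrogenated once more to the dione (closest known type: DDQ/water oxidation of p-hydroxy- and p-methoxybenzylic CH2 and CHOH groups to ketones), and the transient carbinol centre of 9 is erased, so 10 has no stereocentre.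

## Compound list
1 | 5-methoxyresorcinol | COc1cc(O)cc(O)c1 | starting material
2 | 4-hydroxyphenylacetic acid | OC(=O)Cc1ccc(O)cc1 | starting material
3 | 1-(2,4-dihydroxy-6-methoxyphenyl)-2-(4-hydroxyphenyl)ethanone | COc1cc(O)cc(O)c1C(=O)Cc1ccc(O)cc1 | intermediate
4 | prenyl bromide | CC(C)=CCBr | starting material
5 | 1-[2,4-dihydroxy-6-methoxy-3,5-bis(3-methylbut-2-enyl)phenyl]-2-(4-hydroxyphenyl)ethanone | COc1c(CC=C(C)C)c(O)c(CC=C(C)C)c(O)c1C(=O)Cc1ccc(O)cc1 | intermediate
6 | ring A o-quinone methide of 5: C4 carbonyl, (Z)-3-methylbut-2-enylidene at C3, other groups unchanged (not isolated) | CC(C)=C/C=C1\C(=O)C(CC=C(C)C)=C(OC)C(C(=O)Cc2ccc(O)cc2)=C1O | intermediate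
7 | 1-[5-hydroxy-7-methoxy-2,2-dimethyl-8-(3-methylbut-2-enyl)-2H-chromen-6-yl]-2-(4-hydroxyphenyl)ethanone (not isolated) | COc1c(CC=C(C)C)c2c(c(O)c1C(=O)Cc1ccc(O)cc1)C=CC(C)(C)O2 | intermediate
8 | 4-{2-[5-hydroxy-7-methoxy-2,2-dimethyl-8-(3-methylbut-2-enyl)-2H-chromen-6-yl]-2-oxoethylidene}cyclohexa-2,5-dien-1-one (not isolated) | COc1c(CC=C(C)C)c2c(c(O)c1C(=O)C=C1C=CC(=O)C=C1)C=CC(C)(C)O2 | intermediate
9 | 2-hydroxy-1-[5-hydroxy-7-methoxy-2,2-dimethyl-8-(3-methylbut-2-enyl)-2H-chromen-6-yl]-2-(4-hydroxyphenyl)ethanone, racemic (not isolated) | COc1c(CC=C(C)C)c2c(c(O)c1C(=O)C(O)c1ccc(O)cc1)C=CC(C)(C)O2 | intermediate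
10 | 1-[5-hydroxy-7-methoxy-2,2-dimethyl-8-(3-methylbut-2-enyl)-2H-chromen-6-yl]-2-(4-hydroxyphenyl)ethane-1,2-dione | COc1c(CC=C(C)C)c2c(c(O)c1C(=O)C(=O)c1ccc(O)cc1)C=CC(C)(C)O2 | target

Total step count: 3. Longest linear sequence: 3.

## Steps most likely to fail

**Step 3 (highest risk).**
- The C5 prenyl group can also close onto the 4-OH, which gives the linear chromene isomer.
- The only bias toward C3 is steric and statistical. Its quinone methide sits next to a small chelated OH instead of the buttressed OMe, and either flanking OH can give up the proton.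
- A separable mixture with 10 as the larger part is therefore the realistic outcome.
- The methylene oxidation may stall.
- The surviving prenyl group, para to the 2-OH, may be over-oxidised.

Fallback: it sets out from 3 and comes back at 7. One equivalent of 4 under the step 2 conditions gives mainly 1-[2,4-dihydroxy-6-methoxy-3-(3-methylbut-2-enyl)phenyl]-2-(4-hydroxyphenyl)ethanone F6. DDQ (1.1 equiv, dry dioxane) then has only one prenyl group to close, and the chelated 2-OH stays out, which gives 1-(5-hydroxy-7-methoxy-2,2-dimethyl-2H-chromen-6-yl)-2-(4-hydroxyphenyl)ethanone F7. The second prenyl group goes onto the only free carbon of ring A by Friedel–Crafts prenylation (2-methylbut-3-en-2-ol, BF3·OEt2, dioxane, rt). No ortho OH is left there to form a chroman, so this gives 7 as an isolated compound. Compound 7 is then taken to 10 in a separate flask by amine-base autoxidation of the enolate (DABCO, air, DMF, 90 °C) instead of by DDQ.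

**Step 2.**
- 4-O-prenylation, geminal diprenylation at C3 (dearomatised dienone) and incomplete reaction at C5 all compete.
- About 25–35 % of 5 is expected.

Fallback: it sets out from 3 and comes back at 5. NIS (2.05 equiv, MeCN, 0 °C) iodinates the two free carbons of ring A, which are far more activated than ring B, to give 1-(2,4-dihydroxy-3,5-diiodo-6-methoxyphenyl)-2-(4-hydroxyphenyl)ethanone F5. A double Stille coupling with tributyl(3-methylbut-2-enyl)stannane (Pd(PPh3)4, DMF, 90 °C) then gives 5. The halogens fix the positions of the new C–C bonds, and neither O-alkylation nor geminal dialkylation can occur.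

**Step 1.**
- Acylation between the two OH groups gives the 2,6-dihydroxy-4-methoxy ketone. A ratio of about 2–3:1 in favour of 3 is expected.
- Hot BF3·OEt2 may cleave some of the ortho OMe.

Fallback: it sets out from 2 and comes back at 3. Compound 2 is condensed with phloroglucinol (BF3·OEt2, 85 °C) to the symmetric ketone 1-(2,4,6-trihydroxyphenyl)-2-(4-hydroxyphenyl)ethanone F1, where no regiochemical question arises. DMF/MsCl in the same medium closes it to genistein F2, whose pyranone ring ties up one of the two ortho oxygens. PivCl (2.1 equiv, pyridine, 0 °C) acylates the two unchelated phenols to give 7,4'-di-O-pivaloylgenistein F3. MeI/K2CO3/DMF methylates the remaining 5-OH to give 5-O-methyl-7,4'-di-O-pivaloylgenistein F4. Aqueous NaOH/EtOH at reflux removes both pivalates and opens the pyranone by retro-Claisen loss of formate, which gives 3 as a single regioisomer.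

## Further compounds
F1 | step 1 | 1-(2,4,6-trihydroxyphenyl)-2-(4-hydroxyphenyl)ethanone | O=C(Cc1ccc(O)cc1)c1c(O)cc(O)cc1O
F2 | step 1 | genistein | O=c1c(-c2ccc(O)cc2)coc2cc(O)cc(O)c12
F3 | step 1 | 7,4'-di-O-pivaloylgenistein | CC(C)(C)C(=O)Oc1ccc(cc1)-c1coc2cc(OC(=O)C(C)(C)C)cc(O)c2c1=O
F4 | step 1 | 5-O-methyl-7,4'-di-O-pivaloylgenistein | COc1cc(OC(=O)C(C)(C)C)cc2occ(-c3ccc(OC(=O)C(C)(C)C)cc3)c(=O)c12
F5 | step 2 | 1-(2,4-dihydroxy-3,5-diiodo-6-methoxyphenyl)-2-(4-hydroxyphenyl)ethanone | COc1c(I)c(O)c(I)c(O)c1C(=O)Cc1ccc(O)cc1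
F6 | step 3 | 1-[2,4-dihydroxy-6-methoxy-3-(3-methylbut-2-enyl)phenyl]-2-(4-hydroxyphenyl)ethanone | COc1cc(O)c(CC=C(C)C)c(O)c1C(=O)Cc1ccc(O)cc1
F7 | step 3 | 1-(5-hydroxy-7-methoxy-2,2-dimethyl-2H-chromen-6-yl)-2-(4-hydroxyphenyl)ethanone | COc1cc2c(c(O)c1C(=O)Cc1ccc(O)cc1)C=CC(C)(C)O2
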